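## Structural features

The target is a flavone: a benzopyran-4-one (rings A and C fused through C4a–C8a) that carries a 2,4-dihydroxyphenyl ring B on C2 through the C2–C1' bond. Ring C bears a prenyl chain on C3. Ring A is pentasubstituted, with a hydroxyl on C5 hydrogen-bonded to the C4 carbonyl, a 3-methyl-2-oxobutyl chain on C6, a methoxy group on C7 and one free position at C8. There is no stereocentre and no alkene geometry to set, because the prenyl alkene ends in two methyl groups; every problem is one of regiochemistry and functional-group tolerance. The fragile groups are the trisubstituted prenyl alkene (hydration, hydrochlorination or cationic cyclisation in acid), the oxidisable resorcinol ring B, whose 2'-hydroxyl can also attack a 1,3-dicarbonyl, and the enolisable C6 benzyl ketone, which can close onto a free ortho hydroxyl to give a furan. The real difficulty is the crowded seam between rings A and C. Three ring A oxygens must end up as O1, a methyl ether and a free phenol, the C6 chain must sit between two of them, and because two of these oxygens flank C4a the direction of pyranone closure (6- versus 8-substituted flavone) needs a temporary cap on O5. The key step uses C2 itself: it is bonded to C3, C1' and O1 at the oxidation level of a carbonyl, so it can be carbon monoxide inserted between C1' of a ring B aryl bromide and the α-carbon (C3) of a ring A aryl ketone that already carries the prenyl chain.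

## Logic of the disconnections

**23 to 22.** The O5–CH3 bond is the last one made in the backward sense. A methyl cap on O5 is wanted because O5 and O1 both flank C4a: with O5 capped only O1 can close ring C. With O5 and O7 both capped, the C6 ketone has no free ortho hydroxyl with which to form a furan while acid is present. The gain is that the 6- versus 8-substitution question disappears and the ring A starting material can be symmetric. The demand is a dealkylation that tells the peri, carbonyl-chelated O5 methyl from the O7 methyl and spares the prenyl alkene.

**22 to 20 (through 21).** Ring C is opened at O1–C2 and the four acid-labile caps are put back, which gives the open-chain 2-prenyl-1,3-diketone 20. This turns the heterocycle into a carbonyl condensation, so one acid treatment can deprotect and close the ring. The demand is that closure comes from the ring A hydroxyl onto C2 and not from the ring B 2'-hydroxyl onto C4, and that the acid is mild enough for the prenyl group.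

**20 to 15 + 17 + 18.** C2–C3 and C2–C1' are cut and C2 is excised as 18. This is the strategic cut: it separates the molecule into a ring A ketone, a ring B bromide and a one-carbon gas. The demand is a carbonylative coupling at a secondary, hindered enolate carbon with one and only one enolisable ketone present. For that reason the C6 ketone is a dioxolane and the ring A hydroxyl is a methoxymethyl ether in 15, not a free phenol. The ether is chosen for three reasons: it is the group that directs the metalation used to make the ketone, it removes O-aroylation as a competing path, and it is lost in the same acid step as the other caps.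

**15 to 12 + 13.** The bond from C3 to the prenyl CH2 is cut. Alkylating a methyl ketone enolate is much simpler than prenylating a 1,3-diketone, where O- and C-alkylation compete. The demand is mono-alkylation.

**12 to 9 + 10.** The aryl–acyl bond C4a–C4 is cut. In 9 the two remaining ring hydrogens are equivalent and each lies between a methoxymethoxy and a methoxy group, so directed lithiation has only one possible outcome and no Lewis acid touches the dioxolane. The demand is clean acyl transfer without over-addition.

**9 to 7 (through 8), 7 to 6, 6 to 5.** These are changes of protecting group and oxidation level only. The silyl ether is exchanged for the methoxymethyl ether because the first lithiation needs a non-directing group on oxygen and the second needs a directing one. The dioxolane is installed on the ketone, and the ketone comes from the carbinol.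

**5 to 2 + 3 (through 4), 2 to 1.** The bond from C6 to the chain CH2 is cut. The carbon between the two methoxy groups of 2 is the most acidic ring position once the third oxygen carries a bulky silyl group, and the terminal carbon of 3 is the only unhindered electrophilic site. The demand is lithiation at that carbon and not beside the silyloxy group.

**17 to 16.** Two O–C bonds of the acetals are cut; this is a plain protection.

## Other disconnections considered

**Alternative 1:** The cut runs through ring A: C8–C8a, C5–C6, C7–C8 and C4a–C5. It leaves a 4-pyranone that already holds ring B and the prenyl group and has a diazoacetyl group on the carbon that becomes C8a (A1), and an ynol ether that supplies C6 and C7 with the chain as a silyl-protected carbinol (A2). In the forward step, irradiation of A1 would cause a Wolff shift to a pyranonyl ketene, [2+2] addition to A2, four-electron opening of the cyclobutenone and six-electron closure onto the pyranone to give A3.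
- In its favour: ring A is assembled in one operation with O5 free, O7 methylated and the C6 chain in place. The regiochemistry follows from the polarity of the ynol ether, and no chelation-controlled demethylation is needed. On differentiation of the ring A oxygens it is better than the chosen plan.
- Against it: A1 is a fully substituted 2-aryl-3-prenyl-4-pyranone with an acyl handle for diazo transfer, which is longer to make and less convergent than 15. The ketene, and any carbene that escapes the Wolff shift, are generated next to the prenyl alkene. The six-electron closure must engage an electron-poor pyranone double bond. A2 is a sensitive compound with its own multistep preparation.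
- Comparison: the chain arrives at the alcohol oxidation level, so desilylation, oxidation beside a free 5-hydroxyl and acid removal of the acetals would follow A3, three steps against two after the chosen key step. Mechanistically it is a four-bond pericyclic cascade against a two-bond catalytic union. It sets more of the skeleton at once, but on step count and number of uncertain operations the chosen plan should be ahead.

**Alternative 2:** Ring C is cut at C4a–C4, C4–C3 and O1–C2, so that C4, not C2, comes from 18. The partners are the ring A iodophenol A4, one iodination away from 8, and the ring B aryl acetylene A5. With a divalent palladium phosphine precatalyst, reduced in the flask to zerovalent palladium, and a secondary amine, A4 would give an aroylpalladium species, then an ynone, then A6 by 6-endo closure of the phenol.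
- In its favour: ring C closes in the same operation, so no acid cyclodehydration is needed and the question of which phenol attacks which carbonyl never arises. On that point it is better than the chosen plan. It is equal in convergence and in the use of 18 as the one-carbon unit, and A4 takes fewer steps to reach than 15.
- Against it: A6 has hydrogen on C3. The prenyl group would have to be put on the α-carbon of a finished, hindered 2-arylchromone, by C3 metalation and alkylation with 13 or by halogenation and cross-coupling. That adds steps and is a weak bond formation in this series. The di-ortho-substituted, electron-rich A4 should also be slow in oxidative addition, and the ynone can close 5-exo to an aurone.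
- Comparison: about one step fewer before the key step, two or more extra after it. The chosen plan places the prenyl group on a simple methyl ketone before the carbonylation, which is the safer order.

**Alternative 3:** Here ring B is the ring that is made. C1'–C2' and C5'–C6' are cut, leading back to the 2-ethynylchromone A7, with rings A and C complete and the prenyl group and protected chain in place, and the 1-methoxy-1,3-bis(silyloxy)diene A8. The forward step would be a [4+2] cycloaddition in which the alkyne acts as a vinylogous ynone. Loss of the methoxy group as the alcohol and desilylation would aromatise the adduct to the free resorcinol A9.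
- In its favour: ring B needs no protecting groups, its oxygen pattern follows from the polarisation of diene and dienophile, and since ring C exists beforehand the direction of pyranone closure is never in doubt. On protecting-group economy in ring B it is better than the chosen plan. The endgame from A9 (ketal hydrolysis, then 5-O-demethylation) is equal in length.
- Against it: A7 is far from commercial materials, since it needs chromone construction plus an alkyne at C2 beside the 3-prenyl group. The alkyne is only moderately activated and hindered, and a stepwise conjugate addition may stop short of ring closure. A8 is moisture-sensitive.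
- Comparison: structurally it avoids ring B protection. Mechanistically it replaces a catalytic three-component union by a thermal cycloaddition of uncertain rate. On step economy it should be longer, because all the effort moves into A7.

Key step: step 9

Assumption: 2-isopropyloxirane is used as the racemate; the carbinol centre it creates in 5 is removed by oxidation in step 3, and C3 of 20 is enolisable and becomes sp2 in step 10, so the route needs no stereocontrol.

Remark: the ring A hydroxyl of the ketone is carried through the key step as its methoxymethyl ether and the ketone is made by directed lithiation, not by Lewis-acid acylation, which a dioxolane would not survive; the carbon skeletons of 15 and 20 are unchanged by this.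

## Route

Step 1
Reactants: 1 3,5-dimethoxyphenol
Product: 2 (3,5-dimethoxyphenoxy)triisopropylsilane
Conditions: i-Pr3SiCl, imidazole, DMF, rt
Reagents that add atoms: triisopropylsilyl chloride, CC(C)[Si](Cl)(C(C)C)C(C)C
Why: Standard O-silylation of a phenol; the bulky triisopropylsilyl group is chosen because it does not direct ortho-lithiation and resists anionic silyl migration, which leaves the carbon between the two methoxy groups as the metalation site in step 2.

Step 2
Reactants: 2 (3,5-dimethoxyphenoxy)triisopropylsilane; 3 2-isopropyloxirane (racemic)
Product: 5 rac-1-[2,6-dimethoxy-4-(triisopropylsilyloxy)phenyl]-3-methylbutan-2-ol, via aryllithium 4 (not isolated)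
Conditions: n-BuLi, THF, 0 °C to rt; then 3, BF3·OEt2, −78 °C
Reagents that add atoms: none
Why: Directed ortho-metalation at the carbon flanked by two methoxy groups (cooperative direction, silyloxy group too hindered to compete), then BF3-assisted SN2 opening of the monosubstituted epoxide at its CH2 terminus. The new carbinol centre is formed racemic and is deleted in step 3.

Step 3
Reactants: 5 rac-1-[2,6-dimethoxy-4-(triisopropylsilyloxy)phenyl]-3-methylbutan-2-ol
Product: 6 1-[2,6-dimethoxy-4-(triisopropylsilyloxy)phenyl]-3-methylbutan-2-one
Conditions: Dess–Martin periodinane, CH2Cl2, 0 °C to rt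
Reagents that add atoms: none
Why: Dess–Martin oxidation of a secondary alcohol under near-neutral conditions; the electron-rich, fully etherified arene and the silyl ether are not affected.

Step 4
Reactants: 6 1-[2,6-dimethoxy-4-(triisopropylsilyloxy)phenyl]-3-methylbutan-2-one
Product: 7 {4-[(2-isopropyl-1,3-dioxolan-2-yl)methyl]-3,5-dimethoxyphenoxy}triisopropylsilane
Conditions: HOCH2CH2OH, p-TsOH (cat.), toluene, reflux, Dean–Stark
Reagents that add atoms: ethylene glycol, OCCO
Why: Acid-catalysed ketalisation driven by azeotropic removal of water; it masks the more acidic benzyl ketone so that every later base meets one enolisable carbonyl only. Aryl triisopropylsilyl and methyl ethers tolerate catalytic sulfonic acid.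

Step 5
Reactants: 7 {4-[(2-isopropyl-1,3-dioxolan-2-yl)methyl]-3,5-dimethoxyphenoxy}triisopropylsilane
Product: 9 2-[2,6-dimethoxy-4-(methoxymethoxy)benzyl]-2-isopropyl-1,3-dioxolane, via ammonium phenoxide 8 (not isolated)
Conditions: Bu4NF, THF, 0 °C; then MeOCH2Cl, i-Pr2NEt, 0 °C to rt
Reagents that add atoms: chloromethyl methyl ether, COCCl
Why: Fluoride cleaves the aryl silyl ether and the tetrabutylammonium phenoxide is alkylated in the same flask (one-pot desilylation and O-alkylation). The basic medium leaves the dioxolane untouched and installs the ortho-directing group for step 6.

Step 6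
Reactants: 9 2-[2,6-dimethoxy-4-(methoxymethoxy)benzyl]-2-isopropyl-1,3-dioxolane; 10 N-methoxy-N-methylacetamide
Product: 12 1-{3-[(2-isopropyl-1,3-dioxolan-2-yl)methyl]-2,4-dimethoxy-6-(methoxymethoxy)phenyl}ethan-1-one, via aryllithium 11 (not isolated)
Conditions: n-BuLi, THF, 0 °C; then 10, −78 to 0 °C
Reagents that add atoms: none
Why: Directed ortho-metalation: the two remaining ring hydrogens are equivalent and each lies between the methoxymethoxy and a methoxy group, so only one aryllithium can form. Weinreb ketone synthesis then gives the methyl ketone, because the chelated tetrahedral adduct collapses only on work-up; the dioxolane is inert to organolithiums.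

Step 7
Reactants: 12 1-{3-[(2-isopropyl-1,3-dioxolan-2-yl)methyl]-2,4-dimethoxy-6-(methoxymethoxy)phenyl}ethan-1-one; 13 prenyl bromide (1-bromo-3-methylbut-2-ene)
Product: 15 1-{3-[(2-isopropyl-1,3-dioxolan-2-yl)methyl]-2,4-dimethoxy-6-(methoxymethoxy)phenyl}-5-methylhex-4-en-1-one, via lithium enolate 14 (not isolated)
Conditions: LiN(i-Pr)2, THF, −78 °C; then 13, −78 to −20 °C
Reagents that add atoms: none
Why: Kinetic lithium enolate alkylation of the only enolisable carbonyl with a primary allylic bromide (SN2 at the CH2 terminus). Low temperature and a slight deficit of base limit the proton exchange that leads to double alkylation.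

Step 8
Reactants: 16 4-bromoresorcinol
Product: 17 1-bromo-2,4-bis(methoxymethoxy)benzene
Conditions: MeOCH2Cl, i-Pr2NEt, CH2Cl2, 0 °C to rt
Reagents that add atoms: chloromethyl methyl ether, COCCl
Why: Double O-alkylation of a resorcinol to the bis-acetal; base-stable ethers are needed because the coupling partner in step 9 is a sodium enolate.

Step 9
Reactants: 15 1-{3-[(2-isopropyl-1,3-dioxolan-2-yl)methyl]-2,4-dimethoxy-6-(methoxymethoxy)phenyl}-5-methylhex-4-en-1-one; 17 1-bromo-2,4-bis(methoxymethoxy)benzene; 18 carbon monoxide
Product: 20 rac-1-[2,4-bis(methoxymethoxy)phenyl]-3-{3-[(2-isopropyl-1,3-dioxolan-2-yl)methyl]-2,4-dimethoxy-6-(methoxymethoxy)phenyl}-2-(3-methylbut-2-en-1-yl)propane-1,3-dione, via sodium enolate 19 (not isolated)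
Conditions: NaN(SiMe3)2 (2.2 equiv), 1,4-dioxane, 0 °C; then 17, Pd(OAc)2 (5 mol%), Xantphos (6 mol%), CO (5 bar), 80 °C
Reagents that add atoms: none
Why: Pd(OAc)2 (divalent palladium) is reduced in the flask to a zerovalent palladium complex of Xantphos, a wide-bite-angle bisphosphine, which undergoes oxidative addition to 17; CO inserts to give an aroylpalladium bromide that forms C2–C1'. Enolate 19 displaces bromide on palladium and reductive elimination from the C-bound enolate forms C2–C3; the second equivalent of base converts 20 into its diketonate, which removes it from further aroylation and from retro-Claisen cleavage. The closest known reaction type is the palladium-catalysed carbonylative α-arylation of aryl alkyl ketones with aryl bromides to 1,3-diketones, including ketones with an α-methylene group. No ring closes in this step. C3 is formed racemic and is enolisable, so no control element is needed; it becomes sp2 in step 10. The step needs four selectivities: a single enolisable ketone (the C6 ketone is a dioxolane); carbonylative over direct arylation (CO pressure and the wide bite angle favour insertion and acyl reductive elimination); C- over O-aroylation (no free phenol, since the ring A hydroxyl is a methoxymethyl ether); and mono-aroylation (20 has one α-hydrogen and is stored as its anion). The prenyl alkene is a spectator because a trisubstituted alkene inserts into aroylpalladium far more slowly than an enolate is captured.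

Step 10
Reactants: 20 rac-1-[2,4-bis(methoxymethoxy)phenyl]-3-{3-[(2-isopropyl-1,3-dioxolan-2-yl)methyl]-2,4-dimethoxy-6-(methoxymethoxy)phenyl}-2-(3-methylbut-2-en-1-yl)propane-1,3-dione
Product: 22 2-(2,4-dihydroxyphenyl)-5,7-dimethoxy-6-(3-methyl-2-oxobutyl)-3-(3-methylbut-2-en-1-yl)-4H-chromen-4-one, via deprotected diketone 21 (not isolated)
Conditions: 3 M aq. HCl, MeOH, 50 °C
Reagents that add atoms: water, O
Why: Acid cleaves the three methoxymethyl acetals and the dioxolane, and the ring A hydroxyl adds to the ring B carbonyl (6-exo-trig) and dehydrates to the 4H-chromen-4-one (acid cyclodehydration of a 2-hydroxyaryl 1,3-diketone). Closure in this direction is expected because the ring B carbonyl is the less hindered one and its oxocarbenium ion is stabilised by the para oxygen, whereas the ring A carbonyl lies between two ortho substituents. O5 is methylated, so only O1 can close, and the C6 ketone has no free ortho hydroxyl for furan formation.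

Step 11
Reactants: 22 2-(2,4-dihydroxyphenyl)-5,7-dimethoxy-6-(3-methyl-2-oxobutyl)-3-(3-methylbut-2-en-1-yl)-4H-chromen-4-one
Product: 23 2-(2,4-dihydroxyphenyl)-5-hydroxy-7-methoxy-6-(3-methyl-2-oxobutyl)-3-(3-methylbut-2-en-1-yl)-4H-chromen-4-one (target)
Conditions: BCl3, CH2Cl2, −78 to 0 °C; then cold aq. NaHCO3
Reagents that add atoms: none
Why: Chelation-controlled demethylation: boron bridges the C4 carbonyl and the peri O5 in a six-membered chelate and chloride removes that methyl group by SN2, while the O7 methyl has no chelating partner and should persist at low temperature (the known selective 5-O-demethylation of 5-methoxyflavones). A cold, buffered quench keeps the freed 5-hydroxyl from condensing with the C6 ketone.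

## Compound list

1 | 3,5-dimethoxyphenol | COc1cc(O)cc(OC)c1 | starting material
2 | (3,5-dimethoxyphenoxy)triisopropylsilane | COc1cc(O[Si](C(C)C)(C(C)C)C(C)C)cc(OC)c1 | intermediate
3 | 2-isopropyloxirane (racemic) | CC(C)C1CO1 | starting material
4 | [2,6-dimethoxy-4-(triisopropylsilyloxy)phenyl]lithium (formed in the flask) | [Li]c1c(OC)cc(O[Si](C(C)C)(C(C)C)C(C)C)cc1OC | intermediate
5 | rac-1-[2,6-dimethoxy-4-(triisopropylsilyloxy)phenyl]-3-methylbutan-2-ol | COc1cc(O[Si](C(C)C)(C(C)C)C(C)C)cc(OC)c1CC(O)C(C)C | intermediate
6 | 1-[2,6-dimethoxy-4-(triisopropylsilyloxy)phenyl]-3-methylbutan-2-one | COc1cc(O[Si](C(C)C)(C(C)C)C(C)C)cc(OC)c1CC(=O)C(C)C | intermediate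
7 | {4-[(2-isopropyl-1,3-dioxolan-2-yl)methyl]-3,5-dimethoxyphenoxy}triisopropylsilane | COc1cc(O[Si](C(C)C)(C(C)C)C(C)C)cc(OC)c1CC1(C(C)C)OCCO1 | intermediate
8 | 4-[(2-isopropyl-1,3-dioxolan-2-yl)methyl]-3,5-dimethoxyphenol (present in the flask as its tetrabutylammonium phenoxide) | COc1cc(O)cc(OC)c1CC1(C(C)C)OCCO1 | intermediate
9 | 2-[2,6-dimethoxy-4-(methoxymethoxy)benzyl]-2-isopropyl-1,3-dioxolane | COCOc1cc(OC)c(CC2(C(C)C)OCCO2)c(OC)c1 | intermediate
10 | N-methoxy-N-methylacetamide | CON(C)C(C)=O | starting material
11 | {3-[(2-isopropyl-1,3-dioxolan-2-yl)methyl]-2,4-dimethoxy-6-(methoxymethoxy)phenyl}lithium (formed in the flask) | [Li]c1c(OCOC)cc(OC)c(CC2(C(C)C)OCCO2)c1OC | intermediate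
12 | 1-{3-[(2-isopropyl-1,3-dioxolan-2-yl)methyl]-2,4-dimethoxy-6-(methoxymethoxy)phenyl}ethan-1-one | COCOc1cc(OC)c(CC2(C(C)C)OCCO2)c(OC)c1C(C)=O | intermediate
13 | prenyl bromide (1-bromo-3-methylbut-2-ene) | CC(C)=CCBr | starting material
14 | lithium enolate of 12 (formed in the flask) | [Li]OC(=C)c1c(OCOC)cc(OC)c(CC2(C(C)C)OCCO2)c1OC | intermediate
15 | 1-{3-[(2-isopropyl-1,3-dioxolan-2-yl)methyl]-2,4-dimethoxy-6-(methoxymethoxy)phenyl}-5-methylhex-4-en-1-one | COCOc1cc(OC)c(CC2(C(C)C)OCCO2)c(OC)c1C(=O)CCC=C(C)C | intermediate
16 | 4-bromoresorcinol (4-bromobenzene-1,3-diol) | Oc1ccc(Br)c(O)c1 | starting material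
17 | 1-bromo-2,4-bis(methoxymethoxy)benzene | COCOc1ccc(Br)c(OCOC)c1 | intermediate
18 | carbon monoxide | [C-]#[O+] | starting material
19 | sodium enolate of 15 (formed in the flask, enolate geometry not defined) | [Na]OC(=CCC=C(C)C)c1c(OCOC)cc(OC)c(CC2(C(C)C)OCCO2)c1OC | intermediate
20 | rac-1-[2,4-bis(methoxymethoxy)phenyl]-3-{3-[(2-isopropyl-1,3-dioxolan-2-yl)methyl]-2,4-dimethoxy-6-(methoxymethoxy)phenyl}-2-(3-methylbut-2-en-1-yl)propane-1,3-dione | COCOc1cc(OC)c(CC2(C(C)C)OCCO2)c(OC)c1C(=O)C(CC=C(C)C)C(=O)c1ccc(OCOC)cc1OCOC | intermediate
21 | rac-1-(2,4-dihydroxyphenyl)-3-[6-hydroxy-2,4-dimethoxy-3-(3-methyl-2-oxobutyl)phenyl]-2-(3-methylbut-2-en-1-yl)propane-1,3-dione (formed in the flask) | COc1cc(O)c(C(=O)C(CC=C(C)C)C(=O)c2ccc(O)cc2O)c(OC)c1CC(=O)C(C)C | intermediate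
22 | 2-(2,4-dihydroxyphenyl)-5,7-dimethoxy-6-(3-methyl-2-oxobutyl)-3-(3-methylbut-2-en-1-yl)-4H-chromen-4-one | COc1cc2oc(-c3ccc(O)cc3O)c(CC=C(C)C)c(=O)c2c(OC)c1CC(=O)C(C)C | intermediate
23 | 2-(2,4-dihydroxyphenyl)-5-hydroxy-7-methoxy-6-(3-methyl-2-oxobutyl)-3-(3-methylbut-2-en-1-yl)-4H-chromen-4-one | COc1cc2oc(-c3ccc(O)cc3O)c(CC=C(C)C)c(=O)c2c(O)c1CC(=O)C(C)C | target

## Step count and least certain steps

Total step count: 11. Longest linear sequence: 10 (steps 1 to 7, then 9, 10 and 11); step 8 is a one-step side branch.

**Step 9 (key step).** Two things are most likely to go wrong. Oxidative addition of the electron-rich, ortho-alkoxy bromide may be slow under CO, and carbon–carbon bond formation at the secondary, hindered enolate carbon may be outrun by CO-free α-arylation, by O-aroylation to an enol ester or by reduction of the bromide. Residual amide base may also be consumed by CO. The fallback is a crossed Claisen condensation, which gives up the three-component union but forms the same C2–C3 bond. It sets out from 17 and 15: bromine–lithium exchange on 17 with n-BuLi at −78 °C and quenching with methyl chloroformate would give methyl 2,4-bis(methoxymethoxy)benzoate F1, and the lithium enolate of 15 (LiN(SiMe3)2, THF) would be acylated by F1. It returns to the route at 20.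

**Step 10.** Once all three acetals are gone, ring closure may run partly in the wrong direction, with the ring B 2'-hydroxyl attacking the ring A carbonyl. Prolonged warming in acid may also add water, methanol or HCl across the prenyl alkene, and hydrolysis of the hindered dioxolane may lag behind. The fallback changes the ring B protecting groups so that they survive the acid step. It sets out from 16: alkylation with 2-bromopropane and K2CO3 in DMF would give 1-bromo-2,4-di(propan-2-yloxy)benzene F2. The carbonylative coupling of F2 with 15 and 18 would give the diketone rac-1-[2,4-di(propan-2-yloxy)phenyl]-3-{3-[(2-isopropyl-1,3-dioxolan-2-yl)methyl]-2,4-dimethoxy-6-(methoxymethoxy)phenyl}-2-(3-methylbut-2-en-1-yl)propane-1,3-dione F3. Acid would then free only the ring A hydroxyl and the ketone and close ring C without ambiguity to 2-[2,4-di(propan-2-yloxy)phenyl]-5,7-dimethoxy-6-(3-methyl-2-oxobutyl)-3-(3-methylbut-2-en-1-yl)-4H-chromen-4-one F4. BCl3 would remove both isopropyl groups together with the chelated O5 methyl. It returns to the route at 23.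

**Step 11.** HCl released when the ring B phenols bind boron may add to the prenyl alkene. The liberated 5-hydroxyl may condense with the C6 ketone to a furan during an acidic quench, and over-exposure may start to remove the O7 methyl. The fallback replaces the electrophilic boron halide by a chelate-directed nucleophilic dealkylation with MgI2·OEt2 in THF and toluene, where magnesium bridges O5 and the C4 carbonyl and iodide takes the methyl group, so no strong protic acid is produced. It sets out from 22 and returns at 23 without any new compound (F0).

**Step 2.** Metalation may occur partly beside the silyloxy group, followed by silyl migration to carbon, or it may be incomplete. The Lewis acid may also rearrange the epoxide or open it with halide faster than the hindered aryllithium attacks. The fallback fixes the metalation site through a halogen. It sets out from 2: bromination with N-bromosuccinimide in acetonitrile at the position para to the silyloxy group would give (4-bromo-3,5-dimethoxyphenoxy)triisopropylsilane F5, and bromine–lithium exchange with n-BuLi at −78 °C would give 4 regiospecifically, which is opened with 3 as before. It returns to the route at 5.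

**Step 7.** Proton exchange between product and enolate may lead to double alkylation, with some O-alkylation or attack at the tertiary allylic terminus. The fallback brings in the prenyl chain already attached to the acyl group. 5-Methylhex-4-enoic acid F6 (a catalogue compound) would be converted with carbonyldiimidazole and N,O-dimethylhydroxylamine hydrochloride into N-methoxy-N,5-dimethylhex-4-enamide F7, and aryllithium 11, generated from 9 as in step 6, would be acylated by F7. It sets out from 9, bypasses 12 and returns to the route at 15.

## Further compounds

F1 | step 9 | methyl 2,4-bis(methoxymethoxy)benzoate | COCOc1ccc(C(=O)OC)c(OCOC)c1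
F2 | step 10 | 1-bromo-2,4-di(propan-2-yloxy)benzene | CC(C)Oc1ccc(Br)c(OC(C)C)c1
F3 | step 10 | rac-1-[2,4-di(propan-2-yloxy)phenyl]-3-{3-[(2-isopropyl-1,3-dioxolan-2-yl)methyl]-2,4-dimethoxy-6-(methoxymethoxy)phenyl}-2-(3-methylbut-2-en-1-yl)propane-1,3-dione | COCOc1cc(OC)c(CC2(C(C)C)OCCO2)c(OC)c1C(=O)C(CC=C(C)C)C(=O)c1ccc(OC(C)C)cc1OC(C)C
F4 | step 10 | 2-[2,4-di(propan-2-yloxy)phenyl]-5,7-dimethoxy-6-(3-methyl-2-oxobutyl)-3-(3-methylbut-2-en-1-yl)-4H-chromen-4-one | COc1cc2oc(-c3ccc(OC(C)C)cc3OC(C)C)c(CC=C(C)C)c(=O)c2c(OC)c1CC(=O)C(C)C
F0 | step 11 | none | none
F5 | step 2 | (4-bromo-3,5-dimethoxyphenoxy)triisopropylsilane | COc1cc(O[Si](C(C)C)(C(C)C)C(C)C)cc(OC)c1Br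
F6 | step 7 | 5-methylhex-4-enoic acid (purchased) | CC(C)=CCCC(=O)O
F7 | step 7 | N-methoxy-N,5-dimethylhex-4-enamide | CON(C)C(=O)CCC=C(C)C
A1 | alternative 1 | 2-[2,4-bis(methoxymethoxy)phenyl]-6-(2-diazoacetyl)-3-(3-methylbut-2-en-1-yl)-4H-pyran-4-one | [N-]=[N+]=CC(=O)c1cc(=O)c(CC=C(C)C)c(-c2ccc(OCOC)cc2OCOC)o1
A2 | alternative 1 | rac-tert-butyl[(1-methoxy-5-methylhex-1-yn-4-yl)oxy]dimethylsilane | COC#CCC(O[Si](C)(C)C(C)(C)C)C(C)C
A3 | alternative 1 | rac-2-[2,4-bis(methoxymethoxy)phenyl]-6-[2-(tert-butyldimethylsilyloxy)-3-methylbutyl]-5-hydroxy-7-methoxy-3-(3-methylbut-2-en-1-yl)-4H-chromen-4-one | COc1cc2oc(-c3ccc(OCOC)cc3OCOC)c(CC=C(C)C)c(=O)c2c(O)c1CC(O[Si](C)(C)C(C)(C)C)C(C)C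
A4 | alternative 2 | 2-iodo-4-[(2-isopropyl-1,3-dioxolan-2-yl)methyl]-3,5-dimethoxyphenol | COc1cc(O)c(I)c(OC)c1CC1(C(C)C)OCCO1
A5 | alternative 2 | 1-ethynyl-2,4-bis(methoxymethoxy)benzene | C#Cc1ccc(OCOC)cc1OCOC
A6 | alternative 2 | 2-[2,4-bis(methoxymethoxy)phenyl]-6-[(2-isopropyl-1,3-dioxolan-2-yl)methyl]-5,7-dimethoxy-4H-chromen-4-one | COc1cc2oc(-c3ccc(OCOC)cc3OCOC)cc(=O)c2c(OC)c1CC1(C(C)C)OCCO1
A7 | alternative 3 | 2-ethynyl-6-[(2-isopropyl-1,3-dioxolan-2-yl)methyl]-5,7-dimethoxy-3-(3-methylbut-2-en-1-yl)-4H-chromen-4-one | COc1cc2oc(C#C)c(CC=C(C)C)c(=O)c2c(OC)c1CC1(C(C)C)OCCO1
A8 | alternative 3 | 1-methoxy-1,3-bis(trimethylsilyloxy)buta-1,3-diene | COC(O[Si](C)(C)C)=CC(=C)O[Si](C)(C)C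
A9 | alternative 3 | 2-(2,4-dihydroxyphenyl)-6-[(2-isopropyl-1,3-dioxolan-2-yl)methyl]-5,7-dimethoxy-3-(3-methylbut-2-en-1-yl)-4H-chromen-4-one | COc1cc2oc(-c3ccc(O)cc3O)c(CC=C(C)C)c(=O)c2c(OC)c1CC1(C(C)C)OCCO1
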